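(The rate constants stand for no real mixture; the run is a simulation.)

At early times the open intermediate in the west flask is simply what the making step has delivered, because the 15 s half-life of starting material under charged partner is shorter than the 80 s half-life of the open intermediate on its way to product.

    starting material + product ⇌ idle adduct, settled at all times (K1 = 49.7 /M)
    starting material + partner → open intermediate + by-product (k2 = 0.192 /M/s)
    open intermediate → product (k3 = 0.00864 /s)
    open intermediate + capture agent → trapped intermediate (k4 = 0.0380 /M/s)

| setting | east | north-east | south-west | west |
|---|---|---|---|---|
| starting material | 0.39 M | 0.39 M | 0.39 M | 0.39 M |
| partner | 0.600 equiv | 0.600 equiv | 0.600 equiv (fed, over 32.0 s) | 0.600 equiv |
| capture agent | 7.80 mM | 7.80 mM | 7.80 mM | 7.80 mM |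
| remark | a single well-mixed tank run continuously and read at steady state, 120 s in it on average | one stirred flow tank at steady state, fed with the mixture as stated, mean residence time 40 s | a stirred flask in which partner is dosed at a steady rate over 32.0 s without added volume, worked up at 40 s | everything together in a closed stirred flask, run for 40 s |
| time |  |  | 40 s | 40 s |

- the set-up with the highest amount of open intermediate at the outlet or at the end, in percent of the starting material put in ("none" if the first two lie within 2 percentage points) (east / north-east / south-west / west / none)
- amount of open intermediate at the outlet or at the end, in percent of the starting material put in, east
- amount of open intermediate at the outlet or at the end, in percent of the starting material put in, north-east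
- amount of open intermediate at the outlet or at the end, in percent of the starting material put in, south-west
- amount of open intermediate at the outlet or at the end, in percent of the starting material put in, west

- in percentages every species weighs as the starting material in it: one idle adduct counts as two
- for product the idle adduct is counted in
- the stated concentrations are those of everything mixed, before any reaction; amounts are the same in each set-up
- the feed brings no volume worth counting
- in an amount of product, one idle adduct counts as one product
- run time (south-west): 40 s

My bench rule was to take what has been made and subtract a lost share equal to the drain number, the rate constant to product times the mean time held, which for the east tank is 1.04. In the west flask, I supposed that the material was made around 15 s and had waited 24.6 s, so its drain number was 0.212. Setting aside the drain and the idle adduct, I integrated the making step with partner as limiting reagent and found 0.512 of the charge made, which left 0.403 after the correction.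

The subtraction stops working as the drain number nears one, and the east tank stands just past that border, since the correction there exceeds the thing corrected. For tanks I therefore used the balance, in which the surviving share is one over one plus the drain number, and I again set aside the idle adduct, so the amounts made and kept that follow are reckoned ones. The north-east tank, with drain number 0.346, makes 0.388 and keeps 0.288. The east tank makes 0.492 and keeps 0.242. I did not reckon the dosed south-west flask.

The forecast, on the grounds that the intermediate “builds quickly and drains slowly”, named west and gave 22.0% east, 27.4% north-east, 35.0% south-west and 38.7% west, a little below mine in the west flask and in the north-east and east tanks. The simulation gave west as best, with 22.0% east, 27.4% north-east, 34.9% south-west and 39.1% west.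

The half-life of the open intermediate on the way to product, 80 s, is far shorter than its 39 min by capture in the west flask, and at the east outlet product stood at 22.8% against 22.0% open intermediate, a ratio of 1.04 beside the drain number 1.04. Left to 400 s, the west flask, with a drain number of 3.11 for the further 360 s, held 2.46% open intermediate.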